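Which of these flasks gives the largest excess of left-handed product over right-handed product, and how large is that excess in each?

| flask | left-handed substrate | gas | right-handed substrate | temperature | time |
|---|---|---|---|---|---|
| Thursday's | 0.50 M | 200 mM (held) | 0.50 M | 55 °C | 8.0 h |
| Friday's | 0.50 M | 200 mM (held) | 0.50 M | 80 °C | 8.0 h |
| Tuesday's | 0.50 M | 200 mM (held) | 0.50 M | 30 °C | 8.0 h |
| Sunday's | 0.50 M | 200 mM (held) | 0.50 M | 5 °C | 8.0 h |

    right-handed substrate ⇌ achiral form (K7 = 0.74, k7 = 0.19 h⁻¹, Ea7 = 99.0 kJ mol⁻¹, ΔH7 = −27.0 kJ mol⁻¹)
    gas ⇌ partner, rate k2*(csat - [partner]) (k2 = 1.5 h⁻¹, csat = 200 mM)
    achiral form → waste (k3 = 0.23 h⁻¹, Ea3 = 99.0 kJ mol⁻¹)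
    partner + right-handed substrate → right-handed product (k4 = 0.56 M⁻¹ h⁻¹, Ea4 = 63.0 kJ mol⁻¹)
    partner → decomposition product (k5 = 2.0 × 10⁻⁴ h⁻¹, Ea5 = 100 kJ mol⁻¹)
    partner + left-handed substrate → left-handed product (k6 = 0.94 M⁻¹ h⁻¹, Ea6 = 58.0 kJ mol⁻¹)
    left-handed substrate ⇌ achiral form (K7 = 0.74, k7 = 0.19 h⁻¹, Ea7 = 99.0 kJ mol⁻¹, ΔH7 = −27.0 kJ mol⁻¹)
    partner → decomposed reagent (k8 = 0.087 h⁻¹, Ea8 = 95.0 kJ mol⁻¹)
    (constants at 5 °C)

- partner is single-handed; left-handed substrate and right-handed substrate are mirror images of each other, charged as a racemate, each of them at the stated concentration
- at the start none of partner is dissolved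
- constants are those at 5 °C; use the activation energies and enthalpies for any other temperature
- an excess is the difference of the two amounts in percent of their sum
- an excess is below zero if the other one leads
- the handed part of partner does not stay in what it makes, so the products of the two hands are mirror images too

* the best flask by excess of left-handed product over right-handed product; "all alike" if 1.5 percentage points covers them all (Thursday's / Friday's / Tuesday's / Sunday's / all alike)
* excess of left-handed product over right-handed product at the end, Thursday's
* excess of left-handed product over right-handed product at the end, Friday's
* excess of left-handed product over right-handed product at the end, Tuesday's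
* excess of left-handed product over right-handed product at the end, Sunday's

I turned the question round and asked what the numbers would need for the warmest flask to win. Partner enters both product-making rates as the same factor, so it cancels from their ratio, which is the left-handed constant over the right-handed constant, times [left-handed substrate]/[right-handed substrate]. That ratio of constants, the selectivity factor, stood at 1.68 at 5 °C. It moves with temperature through the gap of 5.00 kJ mol⁻¹, the activation energy of the right-handed route minus that of the left-handed route. For the factor to favour the warmest flask, this gap had to be below zero, but the right-handed route had the higher barrier. So warming shrinks the factor, which reaches one at 92.6 °C, and Friday's at 80 °C stood below that.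

The excess equals the factor minus one over the factor plus one where exchange through the achiral form keeps the two substrates equal. On Friday's, the step into the achiral form had a constant of 1690 h⁻¹, against 38.7 h⁻¹ for left-handed product making with partner at its saturation value. Exchange also led on Thursday's and on Tuesday's. So I reckoned 9.40% for Thursday's, 2.94% for Friday's and 16.8% for Tuesday's. On Sunday's the two constants were level, 0.19 h⁻¹ against 0.188 h⁻¹, so the left-handed substrate could fall behind and I gave a bound, under 25.3%. Taking that bound as the score for Sunday's, I chose Sunday's, but this was a judgement and not a proof, since a bound from above does not say how far the flask falls under it.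

The forecast also named Sunday's, with 9.3% for Thursday's, 2.9% for Friday's, 16.1% for Tuesday's and 18% for Sunday's, where it judged that “exchange is slow enough that the left-handed substrate depletes”. It gave a figure for Sunday's where I gave a bound.

The flasks gave Sunday's as best, at 19.2%, then 16.1% for Tuesday's, 9.38% for Thursday's and 2.94% for Friday's. Sunday's still held 24% of its charged left-handed substrate and 31% of its right-handed substrate at 8.00 h. A flask like Friday's kept at 105 °C stood above the crossing, and the same gap gave −2.69%. Its run read −2.69%, with right-handed product ahead, and waste held >99.9% of the charged substrates.

The rate constants were set for the occasion, and the outcome is calculated.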